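## Structural features

The target is a 15-membered ansa-lactam (ring C: N, C1–C11, the ether oxygen, C21, C20) that spans a pentasubstituted benzene (ring A, C16–C21). Ring A is also fused through C16 and C21 to an eight-membered 1-benzoxocane (ring B: O, C11–C15, C16, C21), so rings B and C share the C11–O–C21 unit. Ring B carries the contiguous triad C10 (S, methyl), C11 (R, aryl ether), C12 (S, methoxy) and the 1,3-related C14 (R, methyl). The ansa chain carries the syn pair C6 (S, methoxy) and C7 (S, carbamate) next to the (8Z)-trisubstituted alkene, and the quaternary carbinol C2 (S) next to the lactam carbonyl. The C4 ketone is β to both the C6 methoxy group (E1cB loss of methanol) and the C2 hydroxyl (retro-aldol). The C7 carbamate is allylic and carries N–H, the aminophenol ring is oxidisable, and aldehydes next to C6, C10 and C12 can epimerise. The real difficulty is closing a strained macrocycle that holds a Z-alkene and an anilide flanked by an ortho ether, together with the medium ring B. The key step uses the fact that the lactam nitrogen sits on C20, ortho to the ether oxygen on C21: ring C is closed by joining the C1 primary amide nitrogen to a C20 bromide, not by acylating a hindered, weakly nucleophilic aniline.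

## Logic of the disconnections

46 back to 42 (through 45 and 43): no skeletal bond is cut. The C4 ketone and C18 phenol are masked as dioxolane and methoxymethyl ether, and the carbamate is traced to a silyl-protected C7 hydroxyl. This removes the base-labile β-methoxy/β-hydroxy ketone and the extra N–H from the ring-closing step. The demand is a final acid hydrolysis mild enough for the allylic carbamate.

42 back to 41: the C20–N bond is cut, opening ring C. This replaces a hindered anilide acylation by an N-arylation of a small primary amide and gives an open chain with one aryl bromide and one CONH2. The forward step must favour N- over O-arylation and ring closure over oligomerisation.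

41 back to 26 and 36 (through 40 and 39): the C7–C8 bond is cut between the sp2 carbon of the Z-alkene and the carbinol. This splits the molecule into a ring A/B alkenyl iodide and a C1–C7 aldehyde of similar size. The forward addition must set C7 by chelation to the C6 methoxy group, must exchange iodine in the presence of the aryl bromide, and must spare the dioxolanone that masks C1/C2.

26 back to 19 (through 25, 24, 22 and 21): the C8=C9 bond is cut to a C9 aldehyde, and the C20 bromide is traced to the nitro group. The nitro group thus serves first as activator and then as the source of the halide. The alkene of 19 must be cleaved and reduced before the radical Sandmeyer step, and the olefination must be Z-selective on an epimerisable, β-aryloxy aldehyde.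

19 back to 18: the C21–O bond is cut, opening ring B to a fluoronitroarene with a free C11 hydroxyl. The forward step is a medium-ring nucleophilic aromatic substitution and needs dilution.

18 back to 16 (through 17): the C10–C11 bond is cut to a C11 α-methoxy aldehyde and a crotyl unit, which creates C10 and C11 in one step from C12. The aldehyde is unmasked from a terminal acetonide. The crotylation must be syn-selective and anti to the methoxy group.

16 back to 14 and 4, and 4 back to 1 (through 3): the C15–C16 bond is cut to an alkyl iodide and an aryl bromide, and the C18–O bond is traced to a C–H bond of 1. The nitroarene enters only after all strongly basic steps. The coupling must tolerate nitro and activated fluoride, and the oxygenation must be regioselective.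

14 back to 8 and 6 (through 13, 12, 11 and 10), with 8 from 7 and 6 from 5: the C12–C13 bond is cut between a chiral-pool C13–C15 unit and a glycerate-derived acyl unit whose stereocenter sets C12 and is later excised. The ketone reduction must be chelation-controlled.

36 back to 28 and 31 (through 35, 34 and 33), with 28 from 27 and 31 from 29 (through 30): the C4–C5 bond is cut between the citramalate C1–C4 acyl unit, which brings C2, and a glycidol-derived C5–C7 iodide, which brings C6. The C–C bond formation must avoid a β-methoxy organometallic, and the ketalisation must not eliminate methanol.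

## Other disconnections considered

Alternative 1: The cut is C13–C14 inside ring B, made as an alkene. An acyclic diene A2 (C12 vinyl, C16 2-methylallyl, aryl ether already in place) would be closed with the second-generation Grubbs catalyst to benzoxocine A1, and hydrogenation of A1 would then set C14. In its favour, the aryl ether is made by an easy intermolecular substitution before any ring exists, and metathesis is indifferent to the electron-donating C18 oxygen that slows substitution at C21. On this point of ring-closure mechanism the alternative is the better. Against it, the ring closure forms a trisubstituted alkene from a 1,1-disubstituted olefin and may dimerise. C14 is then created by hydrogenating a trisubstituted alkene in a flexible eight-membered ring that also holds a reducible nitro group, with only a weak directing group nearby. The chosen plan takes C14 from the chiral pool and is the safer on stereochemistry. The alternative addresses ring B only and is complementary to the C20–N closure of ring C. In step count the two are about equal.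

Alternative 2: The cuts are C3–C4 and C4–C5 around the masked C4 carbonyl. Lithiated silyl dithiane A4 would open epoxide A5 at C3, a carbon-to-oxygen silyl shift would regenerate the C4 anion, and this would open epoxide A6 at C5 to give A3. In its favour, two C–C bonds and the whole 1,5-dioxygenated ketone pattern form in one flask, with C2 and C6 from chiral epoxides and C4 already protected. In convergence of the fragment union it is the better of the two, and anion relay chemistry is at least as well precedented as the nickel-mediated ketone synthesis used here. Against it, C1 arrives at the alcohol oxidation level and must be deprotected, oxidised twice and amidated late. The C6 hydroxyl must be methylated after coupling, the aniline must be carried masked, the elaborate epoxide A6 meets a strongly basic carbanion, and the dithiane must be removed near an electron-rich arene and an alkene. It does not close ring C, which would still need a bond to the hindered C20 nitrogen. The shorter coupling is paid for by a longer endgame, so the overall count is not lower.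

Alternative 3: The cut is C1–C2, with C1 supplied by an isocyanide on C20 and C2 by a methyl ketone. The seco compound A8 would cyclise with pyridinium trifluoroacetate in a Passerini-type α-addition, and acyl transfer and hydrolysis would give macrolactam A7. In its favour, one step forms a C–C bond, the amide and the tertiary alcohol. The carbamate can already be in place, which the copper amidation cannot tolerate, so the endgame is shorter and the alternative is equal or better in steps after ring closure. Against it, C2 is created during the macrocyclisation and its configuration rests only on the conformation of the closing ring. Ketones are sluggish Passerini partners, the isocyanide must be made from a hindered aniline on an advanced intermediate, and a dithiane remains to be removed. The chosen plan imports C2 from citramalic acid and is the safer on stereochemistry. Both plans close ring C at the anilide end and differ only in which bond to C1 is formed.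

Key step: step 29

Assumption: 5, 7 and 29 are bought as single enantiomers; 7 is the reduced, brominated form of the (R)-Roche ester and is used in its place to save two steps.
Remark on the chemistry: arene 1 has no oxygen at the position that becomes C18, so this oxygen is introduced in step 1 and carried as the methoxymethyl ether.

## Steps

Step 1
Reactants: 1 1-bromo-2-fluoro-3-nitrobenzene
Product: 3 3-bromo-4-fluoro-5-nitrophenol, via aryl pinacol boronate 2 (not isolated)
Conditions: [Ir(OMe)(cod)]2 (cat.), 4,4'-di-tert-butyl-2,2'-bipyridine, B2pin2, THF, 80 °C; then KHSO5 (Oxone), acetone–H2O, 0 °C to rt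
Reagents that add atoms: potassium peroxymonosulfate, [K+].[O-]S(=O)(=O)OO
Why: Sterically governed iridium-catalysed C–H borylation should select C5, the only C–H without an ortho substituent, and Oxone oxidises the C–B bond to the phenol without a basic medium that would attack the activated C–F bond (one-pot borylation–oxidation).

Step 2
Reactants: 3 3-bromo-4-fluoro-5-nitrophenol
Product: 4 1-bromo-2-fluoro-5-(methoxymethoxy)-3-nitrobenzene
Conditions: MOMCl, i-Pr2NEt, CH2Cl2, 0 °C to rt
Reagents that add atoms: chloromethyl methyl ether, COCCl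
Why: O-Alkylation of the acidic nitrophenol under amine base; the acetal should survive every basic, reductive and organometallic step up to the last one.

Step 3
Reactants: 5 methyl (4R)-2,2-dimethyl-1,3-dioxolane-4-carboxylate
Product: 6 (4R)-N-methoxy-N,2,2-trimethyl-1,3-dioxolane-4-carboxamide
Conditions: MeNH(OMe)·HCl, i-PrMgCl, THF, −20 to 0 °C
Reagents that add atoms: N,O-dimethylhydroxylamine hydrochloride, CNOC.Cl
Why: Weinreb amide formation by magnesium amide aminolysis of the ester at low temperature, which should leave the α-alkoxy stereocenter untouched.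

Step 4
Reactants: 7 (2R)-3-bromo-2-methylpropan-1-ol
Product: 8 [(2R)-3-bromo-2-methylpropoxy](tert-butyl)diphenylsilane
Conditions: TBDPSCl, imidazole, DMF, rt
Reagents that add atoms: tert-butylchlorodiphenylsilane, CC(C)(C)[Si](Cl)(c1ccccc1)c1ccccc1
Why: Standard silylation of the primary alcohol; the bulky silyl ether tolerates Grignard formation, hydride and NaH/MeI.

Step 5
Reactants: 8 [(2R)-3-bromo-2-methylpropoxy](tert-butyl)diphenylsilane, 6 (4R)-N-methoxy-N,2,2-trimethyl-1,3-dioxolane-4-carboxamide
Product: 10 (3S)-4-[(tert-butyldiphenylsilyl)oxy]-1-[(4R)-2,2-dimethyl-1,3-dioxolan-4-yl]-3-methylbutan-1-one, via Grignard reagent 9 (not isolated)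
Conditions: Mg turnings, BrCH2CH2Br (cat.), THF, 45 °C; then 6, THF, 0 °C; aq. NH4Cl
Reagents that add atoms: none
Why: Weinreb ketone synthesis: the Grignard reagent adds once to give a stable magnesium chelate that collapses to the ketone on work-up, forming C12–C13 without over-addition; both stereocenters are spectators.

Step 6
Reactants: 10 (3S)-4-[(tert-butyldiphenylsilyl)oxy]-1-[(4R)-2,2-dimethyl-1,3-dioxolan-4-yl]-3-methylbutan-1-one
Product: 11 (1S,3S)-4-[(tert-butyldiphenylsilyl)oxy]-1-[(4R)-2,2-dimethyl-1,3-dioxolan-4-yl]-3-methylbutan-1-ol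
Conditions: Zn(BH4)2, Et2O, −30 to 0 °C
Reagents that add atoms: none
Why: Chelation-controlled reduction: zinc bridges the ketone and the α-oxygen of the dioxolane and hydride enters on the face of the α-hydrogen, which should give the anti alcohol, that is 12S.

Step 7
Reactants: 11 (1S,3S)-4-[(tert-butyldiphenylsilyl)oxy]-1-[(4R)-2,2-dimethyl-1,3-dioxolan-4-yl]-3-methylbutan-1-ol
Product: 12 tert-butyl{[(2S,4S)-4-[(4R)-2,2-dimethyl-1,3-dioxolan-4-yl]-4-methoxy-2-methylbutyl]oxy}diphenylsilane
Conditions: NaH, MeI, THF–DMF, 0 °C to rt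
Reagents that add atoms: iodomethane, CI
Why: Williamson methylation of the alkoxide installs the C12 methyl ether; no base-sensitive group is present.

Step 8
Reactants: 12 tert-butyl{[(2S,4S)-4-[(4R)-2,2-dimethyl-1,3-dioxolan-4-yl]-4-methoxy-2-methylbutyl]oxy}diphenylsilane
Product: 13 (2S,4S)-4-[(4R)-2,2-dimethyl-1,3-dioxolan-4-yl]-4-methoxy-2-methylbutan-1-ol
Conditions: Bu4NF, THF, rt
Reagents that add atoms: none
Why: Fluoride cleaves the Si–O bond; acetonide and methyl ether are inert.

Step 9
Reactants: 13 (2S,4S)-4-[(4R)-2,2-dimethyl-1,3-dioxolan-4-yl]-4-methoxy-2-methylbutan-1-ol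
Product: 14 (4R)-4-[(1S,3S)-4-iodo-1-methoxy-3-methylbutyl]-2,2-dimethyl-1,3-dioxolane
Conditions: I2, PPh3, imidazole, CH2Cl2, 0 °C
Reagents that add atoms: iodine, II
Why: Appel-type iodination of the primary alcohol under buffered conditions that spare the acetonide.

Step 10
Reactants: 14 (4R)-4-[(1S,3S)-4-iodo-1-methoxy-3-methylbutyl]-2,2-dimethyl-1,3-dioxolane, 4 1-bromo-2-fluoro-5-(methoxymethoxy)-3-nitrobenzene
Product: 16 (4R)-4-{(1S,3R)-4-[2-fluoro-5-(methoxymethoxy)-3-nitrophenyl]-1-methoxy-3-methylbutyl}-2,2-dimethyl-1,3-dioxolane, via alkylzinc iodide 15 (not isolated)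
Conditions: Zn dust (Me3SiCl-activated), LiCl, THF, 40 °C; decant from excess Zn; then 4, Pd(OAc)2 (cat.), SPhos, THF, rt to 45 °C
Reagents that add atoms: none
Why: Negishi coupling: zinc inserts into the primary C–I bond (no β-leaving group) and zerovalent palladium with SPhos couples the alkylzinc with the aryl bromide faster than β-hydride elimination, forming C15–C16; alkylzinc halides tolerate the nitro group and the activated fluoride once excess zinc is removed.

Step 11
Reactants: 16 (4R)-4-{(1S,3R)-4-[2-fluoro-5-(methoxymethoxy)-3-nitrophenyl]-1-methoxy-3-methylbutyl}-2,2-dimethyl-1,3-dioxolane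
Product: 17 (2S,4R)-5-[2-fluoro-5-(methoxymethoxy)-3-nitrophenyl]-2-methoxy-4-methylpentanal
Conditions: H5IO6, EtOAc, 0 °C to rt
Reagents that add atoms: none
Why: Periodic acid hydrolyses the terminal acetonide and cleaves the diol in one flask, unveiling the C11 aldehyde and removing the auxiliary stereocenter; the α-methoxy aldehyde is used crude to avoid epimerisation at C12.

Step 12
Reactants: 17 (2S,4R)-5-[2-fluoro-5-(methoxymethoxy)-3-nitrophenyl]-2-methoxy-4-methylpentanal
Product: 18 (2R,4S,5R,6S)-1-[2-fluoro-5-(methoxymethoxy)-3-nitrophenyl]-4-methoxy-2,6-dimethyloct-7-en-5-ol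
Conditions: (Z)-crotylboronic acid pinacol ester, 4 Å MS, toluene, −20 °C to rt; then N(CH2CH2OH)3
Reagents that add atoms: (Z)-crotylboronic acid pinacol ester, C/C=C\CB1OC(C)(C)C(C)(C)O1
Why: Crotylboration through a closed chair transition state: the Z-boronate gives the 10,11-syn pair and the α-methoxy aldehyde is attacked in the Felkin–Anh (Cornforth) sense, giving 11,12-anti, that is 10S,11R; a matched diisopinocampheyl crotylborane can reinforce the facial control if needed.

Step 13
Reactants: 18 (2R,4S,5R,6S)-1-[2-fluoro-5-(methoxymethoxy)-3-nitrophenyl]-4-methoxy-2,6-dimethyloct-7-en-5-ol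
Product: 19 (2R,3S,5R)-2-[(2S)-but-3-en-2-yl]-3-methoxy-8-(methoxymethoxy)-5-methyl-10-nitro-3,4,5,6-tetrahydro-2H-1-benzoxocine
Conditions: KN(SiMe3)2, THF (0.005 M), 0 °C to rt
Reagents that add atoms: none
Why: Intramolecular nucleophilic aromatic substitution: the C11 alkoxide adds to C21, activated by the ortho nitro group, and fluoride leaves from the Meisenheimer adduct; dilution favours the eight-membered ring B, and C11 keeps its configuration because its C–O bond is not broken.

Step 14
Reactants: 19 (2R,3S,5R)-2-[(2S)-but-3-en-2-yl]-3-methoxy-8-(methoxymethoxy)-5-methyl-10-nitro-3,4,5,6-tetrahydro-2H-1-benzoxocine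
Product: 21 (2S)-2-[(2R,3S,5R)-3-methoxy-8-(methoxymethoxy)-5-methyl-10-nitro-3,4,5,6-tetrahydro-2H-1-benzoxocin-2-yl]propan-1-ol, via nitro aldehyde 20 (not isolated)
Conditions: O3, CH2Cl2–MeOH, −78 °C; Me2S; then NaBH4, −78 to 0 °C
Reagents that add atoms: ozone, [O-][O+]=O
Why: Ozonolysis should cleave only the terminal alkene because the nitro-bearing arene is electron-poor; reduction in the same flask avoids β-elimination of the nitrophenoxide and epimerisation at C10, and removes the alkene before the radical Sandmeyer step.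

Step 15
Reactants: 21 (2S)-2-[(2R,3S,5R)-3-methoxy-8-(methoxymethoxy)-5-methyl-10-nitro-3,4,5,6-tetrahydro-2H-1-benzoxocin-2-yl]propan-1-ol
Product: 22 (2S)-2-[(2R,3S,5R)-10-amino-3-methoxy-8-(methoxymethoxy)-5-methyl-3,4,5,6-tetrahydro-2H-1-benzoxocin-2-yl]propan-1-ol
Conditions: Fe powder, NH4Cl, EtOH–H2O, 70 °C
Reagents that add atoms: none
Why: Béchamp-type iron reduction converts the nitro group into the aniline without touching the aryl ether, the acetal or the alcohol.

Step 16
Reactants: 22 (2S)-2-[(2R,3S,5R)-10-amino-3-methoxy-8-(methoxymethoxy)-5-methyl-3,4,5,6-tetrahydro-2H-1-benzoxocin-2-yl]propan-1-ol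
Product: 24 (2S)-2-[(2R,3S,5R)-10-bromo-3-methoxy-8-(methoxymethoxy)-5-methyl-3,4,5,6-tetrahydro-2H-1-benzoxocin-2-yl]propan-1-ol, via arenediazonium bromide 23 (not isolated)
Conditions: t-BuONO, CuBr2, MeCN, 0 °C to rt
Reagents that add atoms: copper dibromide, Br[Cu]Br
Why: Non-aqueous Sandmeyer bromination: the alkyl nitrite diazotises the aniline and CuBr2 transfers bromine to the aryl radical, installing the C20 bromide; the acid-free medium keeps the methoxymethyl ether.

Step 17
Reactants: 24 (2S)-2-[(2R,3S,5R)-10-bromo-3-methoxy-8-(methoxymethoxy)-5-methyl-3,4,5,6-tetrahydro-2H-1-benzoxocin-2-yl]propan-1-ol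
Product: 25 (2R)-2-[(2R,3S,5R)-10-bromo-3-methoxy-8-(methoxymethoxy)-5-methyl-3,4,5,6-tetrahydro-2H-1-benzoxocin-2-yl]propanal
Conditions: Dess–Martin periodinane, NaHCO3, CH2Cl2, 0 °C
Reagents that add atoms: none
Why: Buffered Dess–Martin oxidation should give the α-chiral, β-aryloxy aldehyde without epimerisation; it is used at once.

Step 18
Reactants: 25 (2R)-2-[(2R,3S,5R)-10-bromo-3-methoxy-8-(methoxymethoxy)-5-methyl-3,4,5,6-tetrahydro-2H-1-benzoxocin-2-yl]propanal
Product: 26 (2R,3S,5R)-10-bromo-2-[(2S,3Z)-4-iodopent-3-en-2-yl]-3-methoxy-8-(methoxymethoxy)-5-methyl-3,4,5,6-tetrahydro-2H-1-benzoxocine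
Conditions: EtPPh3I, n-BuLi, THF, rt; I2, −78 °C; NaN(SiMe3)2, −20 °C; then 25, −78 °C
Reagents that add atoms: ethyltriphenylphosphonium iodide, CC[P+](c1ccccc1)(c1ccccc1)c1ccccc1.[I-]; iodine, II
Why: Stork–Zhao olefination with the α-iodoethylidene ylide gives the Z-2-iodoalkene under kinetic control (iodine cis to C10), which fixes the 8Z geometry; addition at −78 °C should outrun enolisation of the aldehyde.

Step 19
Reactants: 27 (S)-citramalic acid
Product: 28 2-[(4S)-2,2,4-trimethyl-5-oxo-1,3-dioxolan-4-yl]acetic acid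
Conditions: Me2C(OMe)2, PPTS (cat.), acetone, rt
Reagents that add atoms: 2,2-dimethoxypropane, COC(C)(C)OC
Why: Acetonide formation selects the α-hydroxy acid as the five-membered dioxolanone; this differentiates the two carboxyls, protects the tertiary alcohol and activates C1 for later aminolysis, with C2 untouched.

Step 20
Reactants: 29 (2S)-2-[(benzyloxy)methyl]oxirane
Product: 30 (2R)-1-(benzyloxy)-3-iodopropan-2-ol
Conditions: LiI, AcOH, THF, 0 °C to rt
Reagents that add atoms: lithium iodide, [Li+].[I-]
Why: Regioselective opening of the terminal epoxide by iodide at the primary carbon under buffered acid; the stereocenter (future C6) is not involved.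

Step 21
Reactants: 30 (2R)-1-(benzyloxy)-3-iodopropan-2-ol
Product: 31 {[(2R)-3-iodo-2-methoxypropoxy]methyl}benzene
Conditions: MeOTf, 2,6-di-tert-butyl-4-methylpyridine, CH2Cl2, 0 °C to rt
Reagents that add atoms: methyl trifluoromethanesulfonate, COS(=O)(=O)C(F)(F)F
Why: Methylation with methyl triflate and a hindered pyridine avoids alkoxide formation, which would re-close the epoxide.

Step 22
Reactants: 28 2-[(4S)-2,2,4-trimethyl-5-oxo-1,3-dioxolan-4-yl]acetic acid, 31 {[(2R)-3-iodo-2-methoxypropoxy]methyl}benzene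
Product: 33 (5S)-5-[(4S)-5-(benzyloxy)-4-methoxy-2-oxopentyl]-2,2,5-trimethyl-1,3-dioxolan-4-one, via acid chloride 32 (not isolated)
Conditions: (COCl)2, DMF (cat.), CH2Cl2, 0 °C to rt; evaporate; then 31, NiCl2(dme) (cat.), 4,4'-di-tert-butyl-2,2'-bipyridine, Mn powder, DMA, 0 °C to rt
Reagents that add atoms: none
Why: Nickel-catalysed reductive cross-electrophile ketone synthesis: the acyl chloride adds oxidatively to low-valent nickel, the primary iodide enters as a radical and reductive elimination forms C4–C5; the radical pathway avoids the β-methoxy organometallic that would eliminate, and C2 and C6 are remote from the reacting centres.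

Step 23
Reactants: 33 (5S)-5-[(4S)-5-(benzyloxy)-4-methoxy-2-oxopentyl]-2,2,5-trimethyl-1,3-dioxolan-4-one
Product: 34 (5S)-5-({2-[(2S)-3-(benzyloxy)-2-methoxypropyl]-1,3-dioxolan-2-yl}methyl)-2,2,5-trimethyl-1,3-dioxolan-4-one
Conditions: (Me3SiOCH2)2, Me3SiOTf (cat.), CH2Cl2, −78 to −20 °C; pyridine quench
Reagents that add atoms: 1,2-bis(trimethylsilyloxy)ethane, C[Si](C)(C)OCCO[Si](C)(C)C
Why: Noyori ketalisation with the bis-silyl glycol and catalytic silyl triflate at low temperature masks the C4 ketone without the protic acid and heat that would eliminate methanol.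

Step 24
Reactants: 34 (5S)-5-({2-[(2S)-3-(benzyloxy)-2-methoxypropyl]-1,3-dioxolan-2-yl}methyl)-2,2,5-trimethyl-1,3-dioxolan-4-one
Product: 35 (5S)-5-({2-[(2S)-3-hydroxy-2-methoxypropyl]-1,3-dioxolan-2-yl}methyl)-2,2,5-trimethyl-1,3-dioxolan-4-one
Conditions: H2 (1 atm), 10% Pd/C, EtOAc, rt
Reagents that add atoms: none
Why: Hydrogenolysis of the benzyl ether; ketal, dioxolanone and methyl ether are inert.

Step 25
Reactants: 35 (5S)-5-({2-[(2S)-3-hydroxy-2-methoxypropyl]-1,3-dioxolan-2-yl}methyl)-2,2,5-trimethyl-1,3-dioxolan-4-one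
Product: 36 (2S)-2-methoxy-3-(2-{[(4S)-2,2,4-trimethyl-5-oxo-1,3-dioxolan-4-yl]methyl}-1,3-dioxolan-2-yl)propanal
Conditions: Dess–Martin periodinane, NaHCO3, CH2Cl2, 0 °C
Reagents that add atoms: none
Why: Buffered Dess–Martin oxidation to the α-methoxy aldehyde, which is used directly to avoid epimerisation at C6.

Step 26
Reactants: 26 (2R,3S,5R)-10-bromo-2-[(2S,3Z)-4-iodopent-3-en-2-yl]-3-methoxy-8-(methoxymethoxy)-5-methyl-3,4,5,6-tetrahydro-2H-1-benzoxocine, 36 (2S)-2-methoxy-3-(2-{[(4S)-2,2,4-trimethyl-5-oxo-1,3-dioxolan-4-yl]methyl}-1,3-dioxolan-2-yl)propanal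
Product: 39 (7S)-allylic alcohol of the full C1–C21 chain (C1/C2 dioxolanone; C4 dioxolane; C20 bromide), via alkenyllithium 37 (not isolated), via alkenylmagnesium bromide 38 (not isolated)
Conditions: t-BuLi (2.0 equiv), Et2O, −78 °C; MgBr2·OEt2, −78 °C; then 36 (1.3 equiv), CH2Cl2, −78 °C
Reagents that add atoms: none
Why: Iodine–lithium exchange is much faster than bromine–lithium exchange, so two equivalents of t-BuLi at −78 °C should convert only the alkenyl iodide, with retention of the Z geometry. After transmetalation the alkenylmagnesium adds to the Cram chelate of the α-methoxy aldehyde (magnesium between the C7 carbonyl and the C6 methoxy oxygen) from the face opposite C5, giving the 6,7-syn, 7S alcohol. The aldehyde, used in excess, should outcompete the hindered dioxolanone.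

Step 27
Reactants: 39 (7S)-allylic alcohol of the full C1–C21 chain
Product: 40 C7 tert-butyldimethylsilyl ether of 39
Conditions: t-BuMe2SiOTf, 2,6-lutidine, CH2Cl2, −78 °C
Reagents that add atoms: tert-butyldimethylsilyl trifluoromethanesulfonate, CC(C)(C)[Si](C)(C)OS(=O)(=O)C(F)(F)F
Why: Silyl triflate with lutidine silylates the hindered allylic alcohol at −78 °C; it is the only free hydroxyl, because the C2 oxygen is still locked in the dioxolanone.

Step 28
Reactants: 40 C7 tert-butyldimethylsilyl ether of 39
Product: 41 C20 aryl bromide with C1 primary α-hydroxy amide (cyclisation precursor)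
Conditions: NH3 (7 M in MeOH), rt to 40 °C
Reagents that add atoms: ammonia, N
Why: Aminolysis of the activated dioxolanone releases acetone and delivers, in one operation, the primary amide and the free tertiary alcohol.

Step 29
Reactants: 41 C20 aryl bromide with C1 primary α-hydroxy amide (cyclisation precursor)
Product: 42 protected macrolactam (C4 dioxolane; C7 silyl ether; C18 methoxymethyl ether)
Conditions: CuI, MeNHCH2CH2NHMe, K3PO4, toluene (0.003 M), 110 °C
Reagents that add atoms: none
Why: Deprotonation of the primary amide by K3PO4 gives a diamine-ligated amidate of monovalent copper, which adds oxidatively into the C20–Br bond to give an aryl amidate of trivalent copper; reductive elimination forms the C20–N bond and returns monovalent copper. The closest known reaction is the Goldberg-type copper/diamine N-arylation of primary amides with aryl bromides, here run intramolecularly. The 15-membered ring C closes by bond formation between the amide nitrogen and the sp2 carbon C20, with bromide leaving outside the ring (exo mode), under high dilution. No stereocenter is created and none is at risk: C2 is quaternary and C6 cannot enolise while C4 is a ketal. The step needs N- over O-arylation, which the more acidic amide N–H, the bidentate diamine ligand and the steric shielding of the tertiary C2 hydroxyl should provide. It needs ring closure over intermolecular coupling, which dilution and the preorganisation by ring B, the ortho ether oxygen (a possible copper binding site) and the Z-alkene should favour. It also needs the absence of other N–H and base-labile sites, secured by the silyl ether at C7 in place of the carbamate and by the dioxolane at C4.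

Step 30
Reactants: 42 protected macrolactam
Product: 43 C7 alcohol of the macrolactam (C4 dioxolane; C18 methoxymethyl ether)
Conditions: Bu4NF, AcOH, THF, 0 °C to rt
Reagents that add atoms: none
Why: Buffered fluoride removes the C7 silyl ether; with C4 still a ketal, no base-induced elimination is possible.

Step 31
Reactants: 43 C7 alcohol of the macrolactam
Product: 45 C7 carbamate of the macrolactam (C4 dioxolane; C18 methoxymethyl ether), via N-trichloroacetyl carbamate 44 (not isolated)
Conditions: Cl3CC(O)NCO, CH2Cl2, −20 °C; then K2CO3, MeOH, 0 °C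
Reagents that add atoms: trichloroacetyl isocyanate, O=C=NC(=O)C(Cl)(Cl)Cl
Why: Trichloroacetyl isocyanate should acylate the secondary allylic C7 hydroxyl far faster than the hindered tertiary C2 hydroxyl or the anilide N–H; mild methanolysis removes the trichloroacetyl group to leave the primary carbamate.

Step 32
Reactants: 45 C7 carbamate of the macrolactam
Product: 46 target CNP0122739.1
Conditions: 3 M aq. HCl–THF (1:4), rt to 35 °C
Reagents that add atoms: water, O
Why: Specific acid hydrolysis cleaves the methoxymethyl acetal and the dioxolane, the new ketone oxygen coming from water; mild acid near room temperature should leave the allylic carbamate and the β-methoxy ketone intact.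

## Compound list

1 | 1-bromo-2-fluoro-3-nitrobenzene | O=[N+]([O-])c1cccc(Br)c1F | starting material
2 | 2-(3-bromo-4-fluoro-5-nitrophenyl)-4,4,5,5-tetramethyl-1,3,2-dioxaborolane | CC1(C)OB(c2cc(Br)c(F)c([N+](=O)[O-])c2)OC1(C)C | intermediate (not isolated)
3 | 3-bromo-4-fluoro-5-nitrophenol | Oc1cc(Br)c(F)c([N+](=O)[O-])c1 | intermediate
4 | 1-bromo-2-fluoro-5-(methoxymethoxy)-3-nitrobenzene | COCOc1cc(Br)c(F)c([N+](=O)[O-])c1 | intermediate
5 | methyl (4R)-2,2-dimethyl-1,3-dioxolane-4-carboxylate | COC(=O)[C@H]1COC(C)(C)O1 | starting material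
6 | (4R)-N-methoxy-N,2,2-trimethyl-1,3-dioxolane-4-carboxamide | CON(C)C(=O)[C@H]1COC(C)(C)O1 | intermediate
7 | (2R)-3-bromo-2-methylpropan-1-ol | BrC[C@H](C)CO | starting material
8 | [(2R)-3-bromo-2-methylpropoxy](tert-butyl)diphenylsilane | BrC[C@H](C)CO[Si](c1ccccc1)(c1ccccc1)C(C)(C)C | intermediate
9 | bromo{(2R)-3-[(tert-butyldiphenylsilyl)oxy]-2-methylpropyl}magnesium | Br[Mg]C[C@H](C)CO[Si](c1ccccc1)(c1ccccc1)C(C)(C)C | intermediate (not isolated)
10 | (3S)-4-[(tert-butyldiphenylsilyl)oxy]-1-[(4R)-2,2-dimethyl-1,3-dioxolan-4-yl]-3-methylbutan-1-one | CC(C)(C)[Si](c1ccccc1)(c1ccccc1)OC[C@@H](C)CC(=O)[C@H]1COC(C)(C)O1 | intermediate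
11 | (1S,3S)-4-[(tert-butyldiphenylsilyl)oxy]-1-[(4R)-2,2-dimethyl-1,3-dioxolan-4-yl]-3-methylbutan-1-ol | CC(C)(C)[Si](c1ccccc1)(c1ccccc1)OC[C@@H](C)C[C@H](O)[C@H]1COC(C)(C)O1 | intermediate
12 | tert-butyl{[(2S,4S)-4-[(4R)-2,2-dimethyl-1,3-dioxolan-4-yl]-4-methoxy-2-methylbutyl]oxy}diphenylsilane | CC(C)(C)[Si](c1ccccc1)(c1ccccc1)OC[C@@H](C)C[C@H](OC)[C@H]1COC(C)(C)O1 | intermediate
13 | (2S,4S)-4-[(4R)-2,2-dimethyl-1,3-dioxolan-4-yl]-4-methoxy-2-methylbutan-1-ol | OC[C@@H](C)C[C@H](OC)[C@H]1COC(C)(C)O1 | intermediate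
14 | (4R)-4-[(1S,3S)-4-iodo-1-methoxy-3-methylbutyl]-2,2-dimethyl-1,3-dioxolane | IC[C@@H](C)C[C@H](OC)[C@H]1COC(C)(C)O1 | intermediate
15 | {(2S,4S)-4-[(4R)-2,2-dimethyl-1,3-dioxolan-4-yl]-4-methoxy-2-methylbutyl}(iodo)zinc | I[Zn]C[C@@H](C)C[C@H](OC)[C@H]1COC(C)(C)O1 | intermediate (not isolated)
16 | (4R)-4-{(1S,3R)-4-[2-fluoro-5-(methoxymethoxy)-3-nitrophenyl]-1-methoxy-3-methylbutyl}-2,2-dimethyl-1,3-dioxolane | COCOc1cc(C[C@@H](C)C[C@H](OC)[C@H]2COC(C)(C)O2)c(F)c([N+](=O)[O-])c1 | intermediate
17 | (2S,4R)-5-[2-fluoro-5-(methoxymethoxy)-3-nitrophenyl]-2-methoxy-4-methylpentanal | COCOc1cc(C[C@@H](C)C[C@H](OC)C=O)c(F)c([N+](=O)[O-])c1 | intermediate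
18 | (2R,4S,5R,6S)-1-[2-fluoro-5-(methoxymethoxy)-3-nitrophenyl]-4-methoxy-2,6-dimethyloct-7-en-5-ol | COCOc1cc(C[C@@H](C)C[C@H](OC)[C@H](O)[C@@H](C)C=C)c(F)c([N+](=O)[O-])c1 | intermediate
19 | (2R,3S,5R)-2-[(2S)-but-3-en-2-yl]-3-methoxy-8-(methoxymethoxy)-5-methyl-10-nitro-3,4,5,6-tetrahydro-2H-1-benzoxocine | CO[C@H]1C[C@H](C)Cc2cc(OCOC)cc([N+](=O)[O-])c2O[C@@H]1[C@@H](C)C=C | intermediate
20 | (2R)-2-[(2R,3S,5R)-3-methoxy-8-(methoxymethoxy)-5-methyl-10-nitro-3,4,5,6-tetrahydro-2H-1-benzoxocin-2-yl]propanal | CO[C@H]1C[C@H](C)Cc2cc(OCOC)cc([N+](=O)[O-])c2O[C@@H]1[C@@H](C)C=O | intermediate (not isolated)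
21 | (2S)-2-[(2R,3S,5R)-3-methoxy-8-(methoxymethoxy)-5-methyl-10-nitro-3,4,5,6-tetrahydro-2H-1-benzoxocin-2-yl]propan-1-ol | CO[C@H]1C[C@H](C)Cc2cc(OCOC)cc([N+](=O)[O-])c2O[C@@H]1[C@@H](C)CO | intermediate
22 | (2S)-2-[(2R,3S,5R)-10-amino-3-methoxy-8-(methoxymethoxy)-5-methyl-3,4,5,6-tetrahydro-2H-1-benzoxocin-2-yl]propan-1-ol | CO[C@H]1C[C@H](C)Cc2cc(OCOC)cc(N)c2O[C@@H]1[C@@H](C)CO | intermediate
23 | (2R,3S,5R)-2-[(2S)-1-hydroxypropan-2-yl]-3-methoxy-8-(methoxymethoxy)-5-methyl-3,4,5,6-tetrahydro-2H-1-benzoxocine-10-diazonium bromide | CO[C@H]1C[C@H](C)Cc2cc(OCOC)cc([N+]#N)c2O[C@@H]1[C@@H](C)CO.[Br-] | intermediate (not isolated)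
24 | (2S)-2-[(2R,3S,5R)-10-bromo-3-methoxy-8-(methoxymethoxy)-5-methyl-3,4,5,6-tetrahydro-2H-1-benzoxocin-2-yl]propan-1-ol | CO[C@H]1C[C@H](C)Cc2cc(OCOC)cc(Br)c2O[C@@H]1[C@@H](C)CO | intermediate
25 | (2R)-2-[(2R,3S,5R)-10-bromo-3-methoxy-8-(methoxymethoxy)-5-methyl-3,4,5,6-tetrahydro-2H-1-benzoxocin-2-yl]propanal | CO[C@H]1C[C@H](C)Cc2cc(OCOC)cc(Br)c2O[C@@H]1[C@@H](C)C=O | intermediate
26 | (2R,3S,5R)-10-bromo-2-[(2S,3Z)-4-iodopent-3-en-2-yl]-3-methoxy-8-(methoxymethoxy)-5-methyl-3,4,5,6-tetrahydro-2H-1-benzoxocine | CO[C@H]1C[C@H](C)Cc2cc(OCOC)cc(Br)c2O[C@@H]1[C@@H](C)/C=C(/C)I | intermediate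
27 | (S)-citramalic acid, (2S)-2-hydroxy-2-methylbutanedioic acid | C[C@](O)(CC(=O)O)C(=O)O | starting material
28 | 2-[(4S)-2,2,4-trimethyl-5-oxo-1,3-dioxolan-4-yl]acetic acid | C[C@@]1(CC(=O)O)OC(C)(C)OC1=O | intermediate
29 | (2S)-2-[(benzyloxy)methyl]oxirane | c1ccccc1COC[C@@H]1CO1 | starting material
30 | (2R)-1-(benzyloxy)-3-iodopropan-2-ol | O[C@@H](CI)COCc1ccccc1 | intermediate
31 | {[(2R)-3-iodo-2-methoxypropoxy]methyl}benzene | CO[C@@H](CI)COCc1ccccc1 | intermediate
32 | 2-[(4S)-2,2,4-trimethyl-5-oxo-1,3-dioxolan-4-yl]acetyl chloride | C[C@@]1(CC(=O)Cl)OC(C)(C)OC1=O | intermediate (not isolated)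
33 | (5S)-5-[(4S)-5-(benzyloxy)-4-methoxy-2-oxopentyl]-2,2,5-trimethyl-1,3-dioxolan-4-one | C[C@@]1(CC(=O)C[C@H](OC)COCc2ccccc2)OC(C)(C)OC1=O | intermediate
34 | (5S)-5-({2-[(2S)-3-(benzyloxy)-2-methoxypropyl]-1,3-dioxolan-2-yl}methyl)-2,2,5-trimethyl-1,3-dioxolan-4-one | C[C@@]1(CC2(C[C@H](OC)COCc3ccccc3)OCCO2)OC(C)(C)OC1=O | intermediate
35 | (5S)-5-({2-[(2S)-3-hydroxy-2-methoxypropyl]-1,3-dioxolan-2-yl}methyl)-2,2,5-trimethyl-1,3-dioxolan-4-one | C[C@@]1(CC2(C[C@H](OC)CO)OCCO2)OC(C)(C)OC1=O | intermediate
36 | (2S)-2-methoxy-3-(2-{[(4S)-2,2,4-trimethyl-5-oxo-1,3-dioxolan-4-yl]methyl}-1,3-dioxolan-2-yl)propanal | C[C@@]1(CC2(C[C@H](OC)C=O)OCCO2)OC(C)(C)OC1=O | intermediate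
37 | alkenyllithium from 26 (iodine replaced by lithium, alkene geometry retained) | CO[C@H]1C[C@H](C)Cc2cc(OCOC)cc(Br)c2O[C@@H]1[C@@H](C)/C=C(/C)[Li] | intermediate (not isolated)
38 | alkenylmagnesium bromide from 37 (alkene geometry retained) | CO[C@H]1C[C@H](C)Cc2cc(OCOC)cc(Br)c2O[C@@H]1[C@@H](C)/C=C(/C)[Mg]Br | intermediate (not isolated)
39 | (5S)-5-{[2-((2S,3S,4Z,6S)-6-[(2R,3S,5R)-10-bromo-3-methoxy-8-(methoxymethoxy)-5-methyl-3,4,5,6-tetrahydro-2H-1-benzoxocin-2-yl]-3-hydroxy-2-methoxy-4-methylhept-4-en-1-yl)-1,3-dioxolan-2-yl]methyl}-2,2,5-trimethyl-1,3-dioxolan-4-one | CO[C@H]1C[C@H](C)Cc2cc(OCOC)cc(Br)c2O[C@@H]1[C@@H](C)/C=C(/C)[C@H](O)[C@@H](OC)CC3(C[C@]4(C)OC(C)(C)OC4=O)OCCO3 | intermediate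
40 | C7 tert-butyldimethylsilyl ether of 39 | CO[C@H]1C[C@H](C)Cc2cc(OCOC)cc(Br)c2O[C@@H]1[C@@H](C)/C=C(/C)[C@H](O[Si](C)(C)C(C)(C)C)[C@@H](OC)CC3(C[C@]4(C)OC(C)(C)OC4=O)OCCO3 | intermediate
41 | seco amide: (2S)-2-hydroxy-2-methyl-3-[2-(C5–C21 chain)-1,3-dioxolan-2-yl]propanamide with 6S-OMe, 7S-OTBS, 8Z, 10S, 11R, 12S-OMe, 14R, C18 OMOM, C20 Br | CO[C@H]1C[C@H](C)Cc2cc(OCOC)cc(Br)c2O[C@@H]1[C@@H](C)/C=C(/C)[C@H](O[Si](C)(C)C(C)(C)C)[C@@H](OC)CC3(OCCO3)C[C@](C)(O)C(N)=O | intermediate
42 | protected macrolactam (C20–N closed; C4 dioxolane, C7 OTBS, C18 OMOM) | CO[C@H]1C[C@H](C)Cc2cc(OCOC)cc3c2O[C@@H]1[C@@H](C)/C=C(/C)[C@H](O[Si](C)(C)C(C)(C)C)[C@@H](OC)CC4(OCCO4)C[C@](C)(O)C(=O)N3 | intermediate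
43 | macrolactam with free 7-OH (C4 dioxolane, C18 OMOM) | CO[C@H]1C[C@H](C)Cc2cc(OCOC)cc3c2O[C@@H]1[C@@H](C)/C=C(/C)[C@H](O)[C@@H](OC)CC4(OCCO4)C[C@](C)(O)C(=O)N3 | intermediate
44 | macrolactam C7 N-(trichloroacetyl)carbamate | CO[C@H]1C[C@H](C)Cc2cc(OCOC)cc3c2O[C@@H]1[C@@H](C)/C=C(/C)[C@H](OC(=O)NC(=O)C(Cl)(Cl)Cl)[C@@H](OC)CC4(OCCO4)C[C@](C)(O)C(=O)N3 | intermediate (not isolated)
45 | macrolactam C7 carbamate (C4 dioxolane, C18 OMOM) | CO[C@H]1C[C@H](C)Cc2cc(OCOC)cc3c2O[C@@H]1[C@@H](C)/C=C(/C)[C@H](OC(N)=O)[C@@H](OC)CC4(OCCO4)C[C@](C)(O)C(=O)N3 | intermediate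
46 | CNP0122739.1 (2S,6S,7S,8Z,10S,11R,12S,14R) | CO[C@H]1C[C@H](C)Cc2cc(O)cc3c2O[C@@H]1[C@@H](C)/C=C(/C)[C@H](OC(N)=O)[C@@H](OC)CC(=O)C[C@](C)(O)C(=O)N3 | target

## Step count and least certain steps

Total: 32 steps. Longest linear sequence: 22 steps (7 through steps 4–18 and 26–32). The arene (steps 1–2), the Weinreb amide (step 3) and the C1–C7 aldehyde (steps 19–25) are side branches.

Step 29 (key step). Oligomerisation by intermolecular N-arylation and hydrodebromination may compete, because oxidative addition to the electron-rich, ortho-alkoxy aryl bromide is slow and the 15-membered ring with a Z-alkene is strained. Fallback: close ring C at the acyl carbon instead. From 40, amination with benzophenone imine (Pd2(dba)3, BINAP, Cs2CO3, toluene) would give the N-(diphenylmethylidene)arylamine of 40 F6. Aqueous citric acid would then release the C20 aniline of 40 F7. Deprotonation with LiN(SiMe3)2 at high dilution lets the anilide open the dioxolanone with loss of acetone, returning to the route at 42.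

Step 26. The exchange may not be fully selective for iodine over bromine, the alkenyl metal may attack the dioxolanone, and facial selectivity falls if the magnesium chelate is not formed. Fallback: a Nozaki–Hiyama–Kishi coupling of 26 with 36 (CrCl2, NiCl2 cat., DMSO), which leaves the aryl bromide and the dioxolanone alone, would give 39 mixed with the (7R)-epimer of 39 F4. Dess–Martin oxidation of the mixture gives the C7 enone of 39 F5. Corey–Bakshi–Shibata reduction with the (S)-methyl oxazaborolidine and catecholborane, the alkenyl group acting as the large substituent, should return 39.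

Step 22. The reductive coupling may suffer loss of methoxide from an alkyl-metal intermediate, homocoupling of the iodide or decarbonylation. Fallback: displacement of iodide in 31 with PhSO2Na gives {[(2R)-3-(benzyloxy)-2-methoxypropyl]sulfonyl}benzene F2. Its lithio derivative (LiN(SiMe3)2, THF, −78 °C), which does not eliminate at this temperature, is acylated by 32 to the β-keto sulfone F3. Reductive desulfonylation with SmI2 in THF–MeOH returns to the route at 33.

Step 13. Oligomerisation may outrun closure of the eight-membered ring, which is slowed by transannular strain and by the electron-donating C18 oxygen para to fluorine.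

Step 1. The nitro group may be reduced by boron hydride species or may inhibit the iridium catalyst, giving low conversion. Fallback: electrophilic iodination of 1 (N-iodosuccinimide, CF3SO3H) should go para to fluorine and meta to nitro, giving 1-bromo-2-fluoro-5-iodo-3-nitrobenzene F1. Miyaura borylation at the C–I bond (PdCl2(dppf), KOAc, B2pin2, dioxane, 80 °C) returns to the route at 2, which is oxidised to 3 as before.

Step 32. The dioxolane is flanked by two β-oxygen substituents and may hydrolyse slowly, so that forcing acid causes β-elimination of methanol or ionisation of the allylic carbamate. Fallback: unmask in two stages. From 45, ZnBr2 and n-PrSH in CH2Cl2 at 0 °C remove only the methoxymethyl group, giving the C18 phenol C4 dioxolane F8. Transketalisation with PPTS in wet acetone at 45 °C then gives 46.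

## Further compounds

F1 | step 1 | 1-bromo-2-fluoro-5-iodo-3-nitrobenzene | O=[N+]([O-])c1cc(I)cc(Br)c1F
F2 | step 22 | {[(2R)-3-(benzyloxy)-2-methoxypropyl]sulfonyl}benzene | CO[C@@H](CS(=O)(=O)c1ccccc1)COCc1ccccc1
F3 | step 22 | (5S)-5-[(4R)-5-(benzyloxy)-4-methoxy-2-oxo-3-(phenylsulfonyl)pentyl]-2,2,5-trimethyl-1,3-dioxolan-4-one (both C3 epimers) | C[C@@]1(CC(=O)C([C@H](OC)COCc2ccccc2)S(=O)(=O)c2ccccc2)OC(C)(C)OC1=O
F4 | step 26 | (7R)-epimer of 39 | CO[C@H]1C[C@H](C)Cc2cc(OCOC)cc(Br)c2O[C@@H]1[C@@H](C)/C=C(/C)[C@@H](O)[C@@H](OC)CC3(C[C@]4(C)OC(C)(C)OC4=O)OCCO3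
F5 | step 26 | C7 ketone (enone) corresponding to 39 | CO[C@H]1C[C@H](C)Cc2cc(OCOC)cc(Br)c2O[C@@H]1[C@@H](C)/C=C(/C)C(=O)[C@@H](OC)CC3(C[C@]4(C)OC(C)(C)OC4=O)OCCO3
F6 | step 29 | C20 N-(diphenylmethylidene)amine corresponding to 40 | CO[C@H]1C[C@H](C)Cc2cc(OCOC)cc(N=C(c5ccccc5)c5ccccc5)c2O[C@@H]1[C@@H](C)/C=C(/C)[C@H](O[Si](C)(C)C(C)(C)C)[C@@H](OC)CC3(C[C@]4(C)OC(C)(C)OC4=O)OCCO3
F7 | step 29 | C20 aniline corresponding to 40 | CO[C@H]1C[C@H](C)Cc2cc(OCOC)cc(N)c2O[C@@H]1[C@@H](C)/C=C(/C)[C@H](O[Si](C)(C)C(C)(C)C)[C@@H](OC)CC3(C[C@]4(C)OC(C)(C)OC4=O)OCCO3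
F8 | step 32 | C18 phenol of 45 with C4 dioxolane retained | CO[C@H]1C[C@H](C)Cc2cc(O)cc3c2O[C@@H]1[C@@H](C)/C=C(/C)[C@H](OC(N)=O)[C@@H](OC)CC4(OCCO4)C[C@](C)(O)C(=O)N3
A1 | alternative 1 | benzoxocine with C13=C14 alkene (C18 OTIPS, C20 nitro, C9 OTBS) | CO[C@H]1/C=C(/C)Cc2cc(O[Si](C(C)C)(C(C)C)C(C)C)cc([N+](=O)[O-])c2O[C@@H]1[C@@H](C)CO[Si](C)(C)C(C)(C)C
A2 | alternative 1 | acyclic diene: aryl ether with C12 vinyl and C16 2-methylallyl groups | CO[C@@H](C=C)[C@H](Oc1c(CC(C)=C)cc(O[Si](C(C)C)(C(C)C)C(C)C)cc1[N+](=O)[O-])[C@@H](C)CO[Si](C)(C)C(C)(C)C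
A3 | alternative 2 | C1–C21 seco chain with C4 dithiane | CO[C@H]1C[C@H](C)Cc2cc(O[Si](C(C)C)(C(C)C)C(C)C)cc(-n3c(C)ccc3C)c2O[C@@H]1[C@@H](C)/C=C(/C)[C@H](O[Si](C)(C)C(C)(C)C)[C@@H](O)CC4(SCCCS4)C[C@](C)(O[Si](C)(C)C(C)(C)C)CO[Si](CC)(CC)CC
A4 | alternative 2 | tert-butyl(1,3-dithian-2-yl)dimethylsilane | CC(C)(C)[Si](C)(C)C1SCCCS1
A5 | alternative 2 | triethyl{[(2S)-2-methyloxiran-2-yl]methoxy}silane | CC[Si](CC)(CC)OC[C@]1(C)CO1
A6 | alternative 2 | C5–C6 epoxide of the C5–C21 fragment (C7 OTBS, C18 OTIPS, C20 2,5-dimethylpyrrol-1-yl) | CO[C@H]1C[C@H](C)Cc2cc(O[Si](C(C)C)(C(C)C)C(C)C)cc(-n3c(C)ccc3C)c2O[C@@H]1[C@@H](C)/C=C(/C)[C@H](O[Si](C)(C)C(C)(C)C)[C@@H]4CO4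
A7 | alternative 3 | macrolactam with C2 tertiary alcohol and C4 dithiane | CO[C@H]1C[C@H](C)Cc2cc(O[Si](C(C)C)(C(C)C)C(C)C)cc3c2O[C@@H]1[C@@H](C)/C=C(/C)[C@H](OC(N)=O)[C@@H](OC)CC4(SCCCS4)C[C@](C)(O)C(=O)N3
A8 | alternative 3 | seco C20 isocyanide with C2 methyl ketone and C4 dithiane | CO[C@H]1C[C@H](C)Cc2cc(O[Si](C(C)C)(C(C)C)C(C)C)cc([N+]#[C-])c2O[C@@H]1[C@@H](C)/C=C(/C)[C@H](OC(N)=O)[C@@H](OC)CC3(SCCCS3)CC(C)=O
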